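## Structural features

The target 51 is a bicyclic sesquiterpenoid: a ten-membered carbocycle (C1–C10) trans-fused across C7–C8 to an α-methylene-γ-butyrolactone (C11, C12, exocyclic C13, lactone oxygen on C8), with the C6 oxygen esterified by (Z)-4-hydroxy-2-(hydroxymethyl)but-2-enoic acid. Three stereocentres are contiguous, C6 (R), C7 (S) and C8 (R): O6 and C11 are cis on the ring, C11 and O8 are trans, and a fourth centre, C10 (S), carries the methyl group on the far side of the ring. The only ring olefin, C4=C5, is trisubstituted, has C3 and C6 cis within the ring (E by the sequence rules because of C15), bears the C15 hydroxymethyl group and is allylic to the C6 ester. Fragile groups are the methylene lactone (a Michael acceptor), the (Z)-γ-hydroxy enoate (it can close to a butenolide with loss of the C6 oxygen, or isomerise to E), the allylic C6–O bond, and the pair O6/O8, both γ to C12, so that either could lactonise. The real difficulty is the ten-membered ring: direct closure fights entropy and transannular strain while the olefin geometry must be controlled at the same time. The key step exploits that olefinic C5 and oxygenated C8 are joined by the chain C5–C6–C7–C8: a temporary C5–C8 bond turns this chain into a cyclobutane fused to the eight-membered ring C8–C9–C10–C1–C2–C3–C4–C5, and a spiro-oxirane C4–O–C15 stores the olefin, the C15 hydroxyl and the ring size in one strained bicyclic alcohol.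

## Logic of the disconnections

51 to 50: the three O–Si bonds are cut. All free hydroxyls are carried as the same primary silyl ether so that one mild step ends the synthesis; the forward step must spare the methylene lactone and the (Z)-γ-hydroxy enoate.

50 to 43 and 48: the C6–O acyl bond is cut. This makes the route convergent and keeps the base-sensitive side chain out of all enolate chemistry; the forward acylation must reach a hindered allylic alcohol without Z/E isomerisation, and 43 must carry no other free hydroxyl.

48 to 46, 45 and 44: the bond between the carboxyl carbon and C2' is cut, then the C–I and C–H bonds across the former alkyne. The gain is a symmetric four-carbon diol; the forward steps must add hydride and iodine anti and carry the geometry through metalation with retention.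

43 to 42 to 39: the O6–Si bond and then C11=C13 are cut. The one-carbon unit is added late by enolate chemistry, which is why C6 is a silyl ether and not yet an ester at that stage; the forward sequence needs a C6 silyl group that is more labile than the one on C15.

39 to 37, 36, 35 and 34: the lactone O–C8 bond is cut with inversion, and C12 goes back to a protected primary alcohol. Hydride is expected to reach the C8 ketone from the face that gives the alcohol cis to the C7 side chain, so the C–O bond is planned as an SN2 displacement of a sulfonate by the C12 carboxylate; the forward steps need a selective reduction and substitution in preference to elimination.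

34 to 33 to 31 (key): in the reverse sense the C5–C8 σ bond and the C4–O bond of an oxirane are re-formed. The ten-membered ring is traded for a cyclobutane fused to a cyclooctane, both easier to make, and the olefin geometry becomes a question of configuration at C4; the forward step demands anti-periplanar C5–C8 and C4–O bonds and an alkoxide that fragments faster than it does anything else.

31 to 30, 29, 28 and 27: the C4–C15 bond (sulfur ylide on a C4 ketone) is cut and the C4 oxygen is taken back to a silylated carbinol. C8–O stays silylated whenever C4 is a carbonyl, because a free 2-acylcyclobutanol would open by retro-aldol; the forward steps need face-selective ylide attack at C4 and two selective desilylations.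

27 to 25: the C2–C3 bond is cut (olefin metathesis followed by hydrogenation). This leaves two alkenyl chains on neighbouring cyclobutane carbons; closure requires them to be cis.

25 to 22 and 5: the C8–C9 bond is cut (carbonyl addition). The forward addition must avoid enolisation and must enter anti to the C6 and C7 substituents.

22 to 19 and 20: the C5–C4 bond is cut as an aldol, not an acylation, since a 1,3-diketone would defeat the later carbonyl addition. Enolisation must occur at C5 and the electrophile must add trans to the C6 oxygen.

19 to 18, 17, 14 and 15: the C5–C6 and C7–C8 bonds are cut together ([2+2]). Both ring stereocentres then derive from the enol ether geometry and from a removable chiral group on oxygen; the forward step needs high facial selectivity, and the later removal of that group must not harm the C12 ether.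

14 to 13, 11, 9, 10 and 8 (8 from 7 and 6): the C7–C11 bond (acetylide alkylation) and the vinylic C6–O bond are cut, leading to a chiral alcohol, a two-carbon chloroalkene and a protected iodoethanol.

5 to 4, 3, 1 and 2: the C10–C1 bond is cut (auxiliary-controlled allylation), which sets C10 and supplies C9, C10, C1 and C2 plus a disposable methylene.

## Other disconnections considered

Alternative 1: The cut is C7–C8 together with the O8–C12 bond, leading to the open-chain aldehyde A2 with a 2-(bromomethyl)enoate at C11. In the forward sense CrCl2 (divalent chromium) would convert the allylic bromide into an allylchromium that adds through C7 to the C8 aldehyde, and the C8 alkoxide would then close onto the C12 ester to give methylene lactone A1, which is the same compound as 42.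
- In its favour: ring, C7, C8 and the complete methylene lactone arise in one operation, and A1 lies three steps before 51. Neither a C8 inversion nor an enolate methylenation is needed, so on step economy and convergence this plan is the better one. Its reaction type also has firmer precedent than step 19.
- Against it here: the ten-membered ring is closed directly, against entropy and transannular strain, at high dilution with excess chromium salt. The C6/C7 relationship must come from a macrocyclic transition state that cannot be predicted with confidence. The C4=C5 olefin with its C15 oxygen has to be built stereoselectively in A2 beforehand.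
- Comparison: on mechanism the alternative is better established; on control of C7/C8 the two plans are about equal, since both rest on models. On ring strain and on the origin of the olefin geometry the chosen plan is stronger, because the fragmentation is driven by strain release and is stereospecific.

Alternative 2: The cut is C5–C6, leading to iodo aldehyde A4, in which the lactone is already closed, C5 carries iodine and C6 is an aldehyde. CrCl2 (divalent chromium) with catalytic NiCl2 (divalent nickel) would activate the C5–I bond, and the alkenylchromium would add to the aldehyde, closing the ring and creating the C6 carbinol of A3.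
- In its favour: this type of ring closure tolerates lactones and silyl ethers, and the olefin geometry is carried over with retention. The lactone is settled before ring closure, so O6 and O8 never compete; on that point it is better than the chosen plan, which needs a mesylate detour at C8. Its mechanistic precedent is also better.
- Against it here: C6 is created in the macrocyclisation with no nearby control element, and it must come out cis to C11. The aldehyde sits on C7, which is α-stereogenic and β to the lactone oxygen, so epimerisation and β-elimination threaten A4. A3 still needs α-methylenation with strong base, and the ring is again closed directly.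
- Comparison: step count is probably equal or slightly lower. Structurally the chosen plan fixes C6 early and securely by cycloaddition, whereas here C6 is the least certain centre.

Alternative 3: The cut is C6–C7 in the sense of a [2,3]-Wittig retron, leading to the thirteen-membered diallyl ether A6 with oxygen between C6 and C13. n-BuLi would remove a proton from the C6 methylene; the allyloxy carbanion would attack C7 through a five-membered transition state while O–C13 breaks, giving cyclodecenol A5.
- In its favour: like the chosen plan it reaches the ten-membered ring from another ring size and not by direct closure, so the two are equal in concept. The large ether ring is easy to close, two adjacent stereocentres form in one concerted step, and the C13 methylene arrives in place without enolate methylenation, which is better than the chosen plan.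
- Against it here: two allylic ether methylenes (C6 and C13) can be deprotonated and only one is productive, and [1,2]-shift competes. The C6/C7 outcome depends on the C7=C11 geometry and on the macrocycle conformation. Afterwards C12 must be oxidised and lactonised onto O8 while O6, equally γ to C12, is free, and three silyl ethers must be told apart.
- Comparison: step economy is probably equal. On mechanism the rearrangement is known but its regio- and stereocontrol here is less secure than the early, stereospecific cycloaddition of the chosen plan.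

Key step: step 19

Remark on numbering: ring compounds are described with the atom numbers of 51 (C1–C15, C11–C13 for the lactone unit); all compounds are single enantiomers, and only C4 in 21–28 is a mixture of epimers that converges at 29.

Assumption: in step 9 the ketene is taken to approach the s-trans enol ether anti to the aryl group of the 1-(2,4,6-triisopropylphenyl)ethyl residue; should the sense of induction be the opposite, the enantiomeric alcohol is used in step 6 and nothing else changes.

Remark on design: the configurations of 31, 33 and 51 agree atom by atom at C6, C7 and C10. Three design decisions surround the key step: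
- C12 is carried as a 2-naphthylmethyl (NAP) ether, because a p-methoxybenzyl ether would not survive the acid that removes the chiral group in step 10.
- C4 is introduced by aldol addition and C8–O is kept silylated whenever C4 is a ketone, because a free 2-acylcyclobutanol or its alkoxide would open by retro-aldol.
- The lactone is closed at C8 with inversion, because hydride is expected to give the C8 alcohol cis to the side chain.

## Steps

Step 1
Reactants: 1 (R)-4-benzyl-3-propanoyl-1,3-oxazolidin-2-one; 2 allyl bromide
Product: 3 (R)-4-benzyl-3-[(2S)-2-methylpent-4-enoyl]-1,3-oxazolidin-2-one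
Conditions: NaN(SiMe3)2, THF, −78 °C; then 2, −78 → −40 °C
Reagents that add atoms: none
Why: Evans alkylation: the chelated Z-enolate is allylated on the face opposite the benzyl group, which sets C10 as (S).

Step 2
Reactants: 3 (R)-4-benzyl-3-[(2S)-2-methylpent-4-enoyl]-1,3-oxazolidin-2-one
Product: 4 (S)-2-methylpent-4-en-1-ol
Conditions: LiBH4, H2O (1 equiv), Et2O, 0 °C
Reagents that add atoms: none
Why: Reductive cleavage of the N-acyl oxazolidinone by borohydride releases the primary alcohol without touching the stereocentre or the alkene.

Step 3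
Reactants: 4 (S)-2-methylpent-4-en-1-ol
Product: 5 (S)-5-bromo-4-methylpent-1-ene
Conditions: PPh3, CBr4, CH2Cl2, 0 °C
Reagents that add atoms: carbon tetrabromide BrC(Br)(Br)Br
Why: Appel bromination of a primary alcohol; the stereocentre is β to the reacting carbon and is not involved.

Step 4
Reactants: 6 ethane-1,2-diol
Product: 7 2-(naphthalen-2-ylmethoxy)ethan-1-ol
Conditions: NaH, 6 (5 equiv), THF/DMF, 0 °C; then 2-(bromomethyl)naphthalene, rt
Reagents that add atoms: 2-(bromomethyl)naphthalene BrCc1ccc2ccccc2c1
Why: Williamson ether synthesis with excess diol to favour mono-alkylation; the NAP group is chosen because it survives CF3CO2H in step 10 and still falls to DDQ in step 23.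

Step 5
Reactants: 7 2-(naphthalen-2-ylmethoxy)ethan-1-ol
Product: 8 2-[(2-iodoethoxy)methyl]naphthalene
Conditions: I2, PPh3, imidazole, CH2Cl2, 0 °C → rt
Reagents that add atoms: iodine II
Why: Appel-type iodination of a primary alcohol.

Step 6
Reactants: 9 (S)-1-(2,4,6-triisopropylphenyl)ethan-1-ol; 10 trichloroethene
Product: 11 2-[(1S)-1-{[(E)-1,2-dichloroethenyl]oxy}ethyl]-1,3,5-triisopropylbenzene
Conditions: KH, THF, 0 °C; then 10, −50 °C → rt
Reagents that add atoms: none
Why: Base-induced elimination of 10 to dichloroacetylene and anti addition of the potassium alkoxide (addition–elimination) give the (E)-dichlorovinyl ether; the carbinol centre is not touched.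

Step 7
Reactants: 11 2-[(1S)-1-{[(E)-1,2-dichloroethenyl]oxy}ethyl]-1,3,5-triisopropylbenzene; 8 2-[(2-iodoethoxy)methyl]naphthalene
Product: 13 2-({4-[(1S)-1-(2,4,6-triisopropylphenyl)ethoxy]but-3-yn-1-yl}oxymethyl)naphthalene, via lithium alkoxyacetylide 12 (not isolated)
Conditions: n-BuLi (2.4 equiv), THF, −78 → −40 °C; then 8, HMPA, −78 °C → rt
Reagents that add atoms: none
Why: Dehydrochlorination and chlorine–lithium exchange give acetylide 12, which is C-alkylated by the primary iodide (SN2) and forms the C7–C11 bond.

Step 8
Reactants: 13 2-({4-[(1S)-1-(2,4,6-triisopropylphenyl)ethoxy]but-3-yn-1-yl}oxymethyl)naphthalene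
Product: 14 2-({(3Z)-4-[(1S)-1-(2,4,6-triisopropylphenyl)ethoxy]but-3-en-1-yl}oxymethyl)naphthalene
Conditions: H2 (1 atm), Pd/BaSO4, pyridine, rt
Reagents that add atoms: none
Why: Syn semihydrogenation of the alkyne over a poisoned palladium catalyst gives the (Z)-enol ether needed for a cis C6/C7 relationship.

Step 9
Reactants: 14 2-({(3Z)-4-[(1S)-1-(2,4,6-triisopropylphenyl)ethoxy]but-3-en-1-yl}oxymethyl)naphthalene; 15 trichloroacetyl chloride
Product: 17 (2R,3R)-2-[2-(naphthalen-2-ylmethoxy)ethyl]-3-[(1S)-1-(2,4,6-triisopropylphenyl)ethoxy]cyclobutan-1-one, via dichlorocyclobutanone 16 (not isolated)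
Conditions: 15, Zn(Cu), Et2O, 0 °C → rt; filter; then Zn(Cu), NH4Cl, MeOH, rt
Reagents that add atoms: none
Why: Thermal [2+2] cycloaddition of dichloroketene to the enol ether: the carbonyl carbon bonds to C7 and CCl2 to oxygenated C6, the Z geometry becomes the cis C6/C7 relationship, and approach anti to the aryl group of the auxiliary sets both centres; zinc then removes both chlorines by reductive dehalogenation.

Step 10
Reactants: 17 (2R,3R)-2-[2-(naphthalen-2-ylmethoxy)ethyl]-3-[(1S)-1-(2,4,6-triisopropylphenyl)ethoxy]cyclobutan-1-one
Product: 18 (2R,3R)-3-hydroxy-2-[2-(naphthalen-2-ylmethoxy)ethyl]cyclobutan-1-one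
Conditions: CF3CO2H, CH2Cl2, 0 °C
Reagents that add atoms: none
Why: Acidolysis (E1) of the hindered, electron-rich benzylic ether frees the C6 hydroxyl; the NAP ether is not ionised under these conditions.

Step 11
Reactants: 18 (2R,3R)-3-hydroxy-2-[2-(naphthalen-2-ylmethoxy)ethyl]cyclobutan-1-one
Product: 19 (2R,3R)-2-[2-(naphthalen-2-ylmethoxy)ethyl]-3-(triethylsilyloxy)cyclobutan-1-one
Conditions: Et3SiCl, imidazole, CH2Cl2, 0 °C
Reagents that add atoms: chlorotriethylsilane CC[Si](Cl)(CC)CC
Why: Silylation of the secondary alcohol with a base too weak to enolise the β-hydroxy cyclobutanone.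

Step 12
Reactants: 19 (2R,3R)-2-[2-(naphthalen-2-ylmethoxy)ethyl]-3-(triethylsilyloxy)cyclobutan-1-one; 20 acrolein
Product: 22 cyclobutanone with C5–CH(OSiMe3)CH=CH2 trans to C6–OSiEt3 (C4 epimers), via lithium aldolate 21 (not isolated)
Conditions: LiN(i-Pr)2, THF, −78 °C; 20; then Me3SiCl, Et3N, −78 → 0 °C
Reagents that add atoms: chlorotrimethylsilane C[Si](C)(C)Cl
Why: Kinetic deprotonation at the unsubstituted α-carbon C5 and aldol 1,2-addition to acrolein trans to the neighbouring C6 silyloxy group set C5; the aldolate is silylated in the flask to block retro-aldol, and C4 is later oxidised so its configuration does not matter.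

Step 13
Reactants: 22 cyclobutanone with C5–CH(OSiMe3)CH=CH2 trans to C6–OSiEt3 (C4 epimers); 5 (S)-5-bromo-4-methylpent-1-ene
Product: 25 cyclobutane diene with C8–OSiMe3 and the C9 chain cis to C4, via Grignard reagent 23 (not isolated), via dichlorocerium alkoxide 24 (not isolated)
Conditions: 5, Mg, THF; CeCl3, THF, −78 °C; then 22, −78 °C; then Me3SiOTf, −78 → 0 °C
Reagents that add atoms: trimethylsilyl trifluoromethanesulfonate C[Si](C)(C)OS(=O)(=O)C(F)(F)F
Why: Organocerium 1,2-addition avoids enolisation of the cyclobutanone and should enter anti to the cis-disposed C6 silyloxy group and C7 side chain, i.e. syn to the C5 substituent, which sets C8 with C9 cis to C4; the tertiary alkoxide is silylated at once so that C8–O is never free while C4 is a ketone.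

Step 14
Reactants: 25 cyclobutane diene with C8–OSiMe3 and the C9 chain cis to C4
Product: 27 cis-fused bicyclo[6.2.0]decane with C4–OSiMe3 and C8–OSiMe3, via cyclooctene 26 (not isolated)
Conditions: second-generation Grubbs catalyst (H2IMes)(PCy3)Cl2Ru=CHPh (5 mol %), CH2Cl2 (0.002 M), 40 °C; then H2 (5 bar), 40 °C
Reagents that add atoms: none
Why: Ring-closing metathesis of the two terminal alkenes held cis on the cyclobutane closes the eight-membered ring at C2=C3; the ruthenium residue then acts as hydrogenation catalyst under H2 (tandem metathesis–hydrogenation).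

Step 15
Reactants: 27 cis-fused bicyclo[6.2.0]decane with C4–OSiMe3 and C8–OSiMe3
Product: 28 bicyclic C4 alcohol with C8–OSiMe3
Conditions: K2CO3 (0.2 equiv), MeOH, −10 °C
Reagents that add atoms: none
Why: Base-catalysed methanolysis of silyl ethers: the secondary trimethylsilyl ether is far more accessible than the tertiary ring-fusion one and the triethylsilyl ether, so only C4–OH is freed.

Step 16
Reactants: 28 bicyclic C4 alcohol with C8–OSiMe3
Product: 29 bicyclic C4 ketone with C8–OSiMe3
Conditions: Dess–Martin periodinane, NaHCO3, CH2Cl2, 0 °C → rt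
Reagents that add atoms: none
Why: Dess–Martin oxidation of the secondary alcohol under buffered conditions; C8–O is silylated, so the retro-aldol opening of a 2-acylcyclobutanol cannot start.

Step 17
Reactants: 29 bicyclic C4 ketone with C8–OSiMe3
Product: 30 spiro-oxirane with C8–OSiMe3 (C15 syn to H5; oxirane O syn to C6)
Conditions: Me3S+ I−, KN(SiMe3)2, THF, −10 → 0 °C
Reagents that add atoms: trimethylsulfonium iodide C[S+](C)C.[I-]
Why: Corey–Chaykovsky epoxidation: the sulfonium ylide adds irreversibly to the C4 carbonyl from the convex face, anti to cyclobutane carbon C6, and the betaine closes, so C15 ends syn to H5 and the oxirane oxygen syn to C6, which sets C4.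

Step 18
Reactants: 30 spiro-oxirane with C8–OSiMe3 (C15 syn to H5; oxirane O syn to C6)
Product: 31 cis-fused epoxy cyclobutanol (C8–OH free; C6–OSiEt3; C12–ONAP)
Conditions: Bu4NF, AcOH (1:1), THF, 0 °C
Reagents that add atoms: none
Why: Buffered fluoride desilylation removes the trimethylsilyl ether much faster than the triethylsilyl ether and leaves the oxirane intact; without base the alcohol is stable.

Step 19
Reactants: 31 cis-fused epoxy cyclobutanol (C8–OH free; C6–OSiEt3; C12–ONAP)
Product: 33 cyclodecenone with ring-cis C4=C5 and free C15–OH, via potassium cyclobutoxide 32 (not isolated)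
Conditions: KN(SiMe3)2 (1.0 equiv), THF, −78 → −30 °C; then AcOH, −78 °C
Reagents that add atoms: none
Why: Proposed new method: the base converts 31 into cyclobutoxide 32, whose oxygen lone pair pushes into the C8–C5 σ bond while that bond donates into σ*(C4–O) of the oxirane lying anti-periplanar to it, so C8=O and C4=C5 form and the C15 alkoxide is expelled in one concerted heterolysis. The closest known reaction types are Grob fragmentations of epoxy alkoxides to medium-ring ketones and the retro-aldol opening of 2-acylcyclobutanols (de Mayo reaction), but a fused cyclobutanol donor combined with a spiro-oxirane nucleofuge has no direct precedent. No ring is closed by cyclisation: the ten-membered ring appears because the zero bridge of the bicyclo[6.2.0]decane is cut, so the transannular strain of the cyclodecene is paid by release of cyclobutane and oxirane strain. No stereocentre is created; C6, C7 and C10 are spectators and C5 and C8 become trigonal. The selectivities needed are olefin geometry and chemoselectivity. In the only reactive conformer C3 is synclinal to both C8 and C6 and the oxirane oxygen is anti to C8, an arrangement that the C4 configuration from step 17 makes possible, so C3 and C6 emerge cis in the ring and C15 trans to C6. Fragmentation must outrun attack of the alkoxide on C15 (a 5-endo oxirane opening with poor orbital alignment), transfer of the C6 silyl group to O8 and β-elimination of the C6 silyloxy group from the product ketone. One equivalent of a soluble base, low temperature and a cold acidic quench are chosen for that reason.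

Step 20
Reactants: 33 cyclodecenone with ring-cis C4=C5 and free C15–OH
Product: 34 cyclodecenone C15 tert-butyldimethylsilyl ether
Conditions: t-BuMe2SiCl, imidazole, CH2Cl2, 0 °C
Reagents that add atoms: tert-butyldimethylsilyl chloride CC(C)(C)[Si](C)(C)Cl
Why: Silylation of the primary allylic alcohol with imidazole, mild enough for the β-silyloxy ketone.

Step 21
Reactants: 34 cyclodecenone C15 tert-butyldimethylsilyl ether
Product: 35 C8 alcohol with O8 cis to the C7 side chain (8-epi)
Conditions: LiBH(s-Bu)3, THF, −78 °C; then NaBO3·4H2O, H2O, 0 °C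
Reagents that add atoms: none
Why: Reduction of a medium-ring ketone by a bulky borohydride: hydride should enter from the periphery, anti to ring bond C7–C6 in the conformer where the C7 side chain flanks the carbonyl oxygen, which gives the alcohol cis to that side chain. This outcome is used on purpose, because step 24 inverts C8.

Step 22
Reactants: 35 C8 alcohol with O8 cis to the C7 side chain (8-epi)
Product: 36 C8 methanesulfonate
Conditions: MeSO2Cl, Et3N, CH2Cl2, −20 °C
Reagents that add atoms: methanesulfonyl chloride CS(=O)(=O)Cl
Why: Sulfonylation of the secondary alcohol with retention at C8.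

Step 23
Reactants: 36 C8 methanesulfonate
Product: 37 C12 primary alcohol C8 methanesulfonate
Conditions: DDQ, CH2Cl2/pH 7 buffer (10:1), 0 °C → rt
Reagents that add atoms: none
Why: Oxidative cleavage of the NAP ether by DDQ (hydride abstraction, then hydrolysis of the oxocarbenium ion); silyl ethers, mesylate and the trisubstituted alkene are inert.

Step 24
Reactants: 37 C12 primary alcohol C8 methanesulfonate
Product: 39 trans-fused 8,12-lactone (C6–OSiEt3; C15–OSi(t-Bu)Me2), via C12 carboxylic acid 38 (not isolated)
Conditions: TEMPO (cat.), PhI(OAc)2, MeCN/pH 7 buffer, rt; then Cs2CO3, DMF, 40 °C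
Reagents that add atoms: water O
Why: Nitroxyl-catalysed oxidation of the primary alcohol to the carboxylic acid, then intramolecular SN2 displacement (5-exo-tet) of the C8 mesylate by the carboxylate with inversion, which sets C8 as (R) and gives the trans-fused lactone.

Step 25
Reactants: 39 trans-fused 8,12-lactone (C6–OSiEt3; C15–OSi(t-Bu)Me2)
Product: 42 α-methylene lactone (C6–OSiEt3; C15–OSi(t-Bu)Me2), via Mannich base 40 (not isolated), via ammonium iodide 41 (not isolated)
Conditions: LiN(i-Pr)2, THF, −78 °C; CH2=NMe2+ I−, −78 °C → rt; then MeI, MeOH, rt; then NaHCO3 (aq), CH2Cl2, rt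
Reagents that add atoms: N,N-dimethylmethyleneiminium iodide C=[N+](C)C.[I-]
Why: α-Methylenation of the lactone by Mannich reaction of its lithium enolate with Eschenmoser's salt, N-methylation and base-induced elimination of trimethylamine (Hofmann-type).

Step 26
Reactants: 42 α-methylene lactone (C6–OSiEt3; C15–OSi(t-Bu)Me2)
Product: 43 C6 alcohol (C15–OSi(t-Bu)Me2)
Conditions: PPTS (cat.), MeOH/CH2Cl2 (1:1), 0 °C
Reagents that add atoms: none
Why: Acid-catalysed methanolysis removes the secondary triethylsilyl ether faster than the primary tert-butyldimethylsilyl ether.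

Step 27
Reactants: 44 but-2-yne-1,4-diol
Product: 45 (Z)-2-iodobut-2-ene-1,4-diol
Conditions: NaAlH2(OCH2CH2OMe)2, THF, 0 °C → rt; then I2, −78 °C
Reagents that add atoms: iodine II
Why: Hydroxyl-directed trans-hydroalumination of the alkyne and iodinolysis of the alkenylalane with retention place iodine cis to C4; the diol is symmetric, so regiochemistry is not an issue.

Step 28
Reactants: 45 (Z)-2-iodobut-2-ene-1,4-diol
Product: 46 (Z)-1,4-bis(tert-butyldimethylsilyloxy)-2-iodobut-2-ene
Conditions: t-BuMe2SiCl, imidazole, DMF, rt
Reagents that add atoms: tert-butyldimethylsilyl chloride CC(C)(C)[Si](C)(C)Cl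
Why: Silylation of both primary alcohols.

Step 29
Reactants: 46 (Z)-1,4-bis(tert-butyldimethylsilyloxy)-2-iodobut-2-ene
Product: 48 (Z)-4-(tert-butyldimethylsilyloxy)-2-[(tert-butyldimethylsilyloxy)methyl]but-2-enoic acid, via alkenylmagnesium chloride 47 (not isolated)
Conditions: i-PrMgCl·LiCl, THF, −40 °C; then CO2, −40 °C → rt; aq. HCl to pH 3
Reagents that add atoms: carbon dioxide O=C=O
Why: Iodine–magnesium exchange with retention of alkene geometry and carboxylation of the alkenyl Grignard reagent; at −40 °C the magnesium species should neither eliminate the allylic silyloxy group nor accept a silyl group from the cis oxygen.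

Step 30
Reactants: 43 C6 alcohol (C15–OSi(t-Bu)Me2); 48 (Z)-4-(tert-butyldimethylsilyloxy)-2-[(tert-butyldimethylsilyloxy)methyl]but-2-enoic acid
Product: 50 tris(tert-butyldimethylsilyl) ether of 51, via mixed anhydride 49 (not isolated)
Conditions: 48, 2,4,6-Cl3C6H2COCl, Et3N, toluene, rt; then 43, DMAP (cat.), toluene, rt
Reagents that add atoms: none
Why: Yamaguchi esterification through the mixed anhydride: the hindered aroyl carbonyl steers the alcohol to the enoyl carbonyl, C6 reacts with retention, and DMAP is kept catalytic to limit Z-to-E isomerisation of the enoate.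

Step 31
Reactants: 50 tris(tert-butyldimethylsilyl) ether of 51
Product: 51 CNP0131216.1
Conditions: HF·pyridine, pyridine, THF, 0 °C → rt
Reagents that add atoms: none
Why: Fluoride-mediated cleavage of the three primary silyl ethers under buffered, weakly acidic conditions that spare the methylene lactone, both esters and the (Z)-γ-hydroxy enoate.

## Compound list

1 | (R)-4-benzyl-3-propanoyl-1,3-oxazolidin-2-one | CCC(=O)N1[C@H](Cc2ccccc2)COC1=O | starting material
2 | allyl bromide | C=CCBr | starting material
3 | (R)-4-benzyl-3-[(2S)-2-methylpent-4-enoyl]-1,3-oxazolidin-2-one | C=CC[C@H](C)C(=O)N1[C@H](Cc2ccccc2)COC1=O | intermediate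
4 | (S)-2-methylpent-4-en-1-ol | OC[C@@H](C)CC=C | intermediate
5 | (S)-5-bromo-4-methylpent-1-ene | BrC[C@@H](C)CC=C | intermediate
6 | ethane-1,2-diol | OCCO | starting material
7 | 2-(naphthalen-2-ylmethoxy)ethan-1-ol | OCCOCc1ccc2ccccc2c1 | intermediate
8 | 2-[(2-iodoethoxy)methyl]naphthalene | ICCOCc1ccc2ccccc2c1 | intermediate
9 | (S)-1-(2,4,6-triisopropylphenyl)ethan-1-ol | C[C@H](O)c1c(C(C)C)cc(C(C)C)cc1C(C)C | starting material
10 | trichloroethene | ClC=C(Cl)Cl | starting material
11 | 2-[(1S)-1-{[(E)-1,2-dichloroethenyl]oxy}ethyl]-1,3,5-triisopropylbenzene | C[C@H](O/C(Cl)=C\Cl)c1c(C(C)C)cc(C(C)C)cc1C(C)C | intermediate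
12 | lithium 2-[(1S)-1-(2,4,6-triisopropylphenyl)ethoxy]ethynide | C[C@H](OC#C[Li])c1c(C(C)C)cc(C(C)C)cc1C(C)C | intermediate (not isolated)
13 | 2-({4-[(1S)-1-(2,4,6-triisopropylphenyl)ethoxy]but-3-yn-1-yl}oxymethyl)naphthalene | C[C@H](OC#CCCOCc1ccc2ccccc2c1)c1c(C(C)C)cc(C(C)C)cc1C(C)C | intermediate
14 | 2-({(3Z)-4-[(1S)-1-(2,4,6-triisopropylphenyl)ethoxy]but-3-en-1-yl}oxymethyl)naphthalene | C[C@H](O/C=C\CCOCc1ccc2ccccc2c1)c1c(C(C)C)cc(C(C)C)cc1C(C)C | intermediate
15 | trichloroacetyl chloride | ClC(=O)C(Cl)(Cl)Cl | starting material
16 | (3S,4R)-2,2-dichloro-4-[2-(naphthalen-2-ylmethoxy)ethyl]-3-[(1S)-1-(2,4,6-triisopropylphenyl)ethoxy]cyclobutan-1-one | O=C1C(Cl)(Cl)[C@@H](O[C@@H](C)c2c(C(C)C)cc(C(C)C)cc2C(C)C)[C@H]1CCOCc1ccc2ccccc2c1 | intermediate (not isolated)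
17 | (2R,3R)-2-[2-(naphthalen-2-ylmethoxy)ethyl]-3-[(1S)-1-(2,4,6-triisopropylphenyl)ethoxy]cyclobutan-1-one | O=C1C[C@@H](O[C@@H](C)c2c(C(C)C)cc(C(C)C)cc2C(C)C)[C@H]1CCOCc1ccc2ccccc2c1 | intermediate
18 | (2R,3R)-3-hydroxy-2-[2-(naphthalen-2-ylmethoxy)ethyl]cyclobutan-1-one | O=C1C[C@@H](O)[C@H]1CCOCc1ccc2ccccc2c1 | intermediate
19 | (2R,3R)-2-[2-(naphthalen-2-ylmethoxy)ethyl]-3-(triethylsilyloxy)cyclobutan-1-one | O=C1C[C@@H](O[Si](CC)(CC)CC)[C@H]1CCOCc1ccc2ccccc2c1 | intermediate
20 | acrolein | C=CC=O | starting material
21 | lithium aldolate: cyclobutanone 19 carrying CH(OLi)CH=CH2 at C5, trans to C6–OSiEt3 (C4 epimers) | O=C1[C@H](C(O[Li])C=C)[C@@H](O[Si](CC)(CC)CC)[C@H]1CCOCc1ccc2ccccc2c1 | intermediate (not isolated)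
22 | cyclobutanone with C5–CH(OSiMe3)CH=CH2 trans to C6–OSiEt3; C6–OSiEt3 and C7–CH2CH2ONAP cis (C4 epimers) | O=C1[C@H](C(O[Si](C)(C)C)C=C)[C@@H](O[Si](CC)(CC)CC)[C@H]1CCOCc1ccc2ccccc2c1 | intermediate
23 | [(2S)-2-methylpent-4-en-1-yl]magnesium bromide | Br[Mg]C[C@@H](C)CC=C | intermediate (not isolated)
24 | dichlorocerium C8 alkoxide of the adduct of 23 and 22 (C9 chain cis to C4) | Cl[Ce](Cl)O[C@@]1(C[C@@H](C)CC=C)[C@H](C(O[Si](C)(C)C)C=C)[C@@H](O[Si](CC)(CC)CC)[C@H]1CCOCc1ccc2ccccc2c1 | intermediate (not isolated)
25 | cyclobutane diene: C8 bears OSiMe3 and the (2S)-2-methylpent-4-enyl chain (cis to C4); C5 bears CH(OSiMe3)CH=CH2; C6–OSiEt3; C7–CH2CH2ONAP | C[Si](C)(C)O[C@@]1(C[C@@H](C)CC=C)[C@H](C(O[Si](C)(C)C)C=C)[C@@H](O[Si](CC)(CC)CC)[C@H]1CCOCc1ccc2ccccc2c1 | intermediate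
26 | cis-fused bicyclo[6.2.0]decene with cis C2=C3; C4–OSiMe3; C8–OSiMe3; C6–OSiEt3; C12–ONAP; (10S)-methyl | C[Si](C)(C)O[C@@]12C[C@@H](C)C/C=C\C(O[Si](C)(C)C)[C@@H]1[C@@H](O[Si](CC)(CC)CC)[C@H]2CCOCc1ccc2ccccc2c1 | intermediate (not isolated)
27 | cis-fused bicyclo[6.2.0]decane; C4–OSiMe3 (epimers); C8–OSiMe3; C6–OSiEt3; C12–ONAP | C[Si](C)(C)O[C@@]12C[C@@H](C)CCCC(O[Si](C)(C)C)[C@@H]1[C@@H](O[Si](CC)(CC)CC)[C@H]2CCOCc1ccc2ccccc2c1 | intermediate
28 | bicyclic C4 alcohol (epimers); C8–OSiMe3; C6–OSiEt3; C12–ONAP | C[Si](C)(C)O[C@@]12C[C@@H](C)CCCC(O)[C@@H]1[C@@H](O[Si](CC)(CC)CC)[C@H]2CCOCc1ccc2ccccc2c1 | intermediate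
29 | bicyclic C4 ketone; C8–OSiMe3; C6–OSiEt3; C12–ONAP | C[Si](C)(C)O[C@@]12C[C@@H](C)CCCC(=O)[C@@H]1[C@@H](O[Si](CC)(CC)CC)[C@H]2CCOCc1ccc2ccccc2c1 | intermediate
30 | C4 spiro-oxirane (C15 syn to H5; oxirane O syn to C6); C8–OSiMe3; C6–OSiEt3; C12–ONAP | C[Si](C)(C)O[C@@]12C[C@@H](C)CCC[C@@]3(CO3)[C@@H]1[C@@H](O[Si](CC)(CC)CC)[C@H]2CCOCc1ccc2ccccc2c1 | intermediate
31 | cis-fused bicyclo[6.2.0]decan-1-ol with C4 spiro-oxirane; C6–OSiEt3; C12–ONAP (key-step precursor) | O[C@@]12C[C@@H](C)CCC[C@@]3(CO3)[C@@H]1[C@@H](O[Si](CC)(CC)CC)[C@H]2CCOCc1ccc2ccccc2c1 | intermediate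
32 | potassium C8 alkoxide of 31 | [O-][C@@]12C[C@@H](C)CCC[C@@]3(CO3)[C@@H]1[C@@H](O[Si](CC)(CC)CC)[C@H]2CCOCc1ccc2ccccc2c1.[K+] | intermediate (not isolated)
33 | cyclodecenone: C8 ketone; ring-cis C4=C5 with free C15–OH; C6–OSiEt3; C7–CH2CH2ONAP; (10S)-methyl (key-step product) | O=C1C[C@@H](C)CCC/C(CO)=C\[C@@H](O[Si](CC)(CC)CC)[C@H]1CCOCc1ccc2ccccc2c1 | intermediate
34 | cyclodecenone with C15–OSi(t-Bu)Me2; C6–OSiEt3; C12–ONAP | O=C1C[C@@H](C)CCC/C(CO[Si](C)(C)C(C)(C)C)=C\[C@@H](O[Si](CC)(CC)CC)[C@H]1CCOCc1ccc2ccccc2c1 | intermediate
35 | C8 alcohol with O8 cis to the C7 side chain (8-epi); C15–OSi(t-Bu)Me2; C6–OSiEt3; C12–ONAP | O[C@H]1C[C@@H](C)CCC/C(CO[Si](C)(C)C(C)(C)C)=C\[C@@H](O[Si](CC)(CC)CC)[C@H]1CCOCc1ccc2ccccc2c1 | intermediate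
36 | C8 methanesulfonate of 35 | CS(=O)(=O)O[C@H]1C[C@@H](C)CCC/C(CO[Si](C)(C)C(C)(C)C)=C\[C@@H](O[Si](CC)(CC)CC)[C@H]1CCOCc1ccc2ccccc2c1 | intermediate
37 | C12 primary alcohol; C8 methanesulfonate | CS(=O)(=O)O[C@H]1C[C@@H](C)CCC/C(CO[Si](C)(C)C(C)(C)C)=C\[C@@H](O[Si](CC)(CC)CC)[C@H]1CCO | intermediate
38 | C12 carboxylic acid; C8 methanesulfonate | CS(=O)(=O)O[C@H]1C[C@@H](C)CCC/C(CO[Si](C)(C)C(C)(C)C)=C\[C@@H](O[Si](CC)(CC)CC)[C@H]1CC(=O)O | intermediate (not isolated)
39 | trans-fused 8,12-lactone (8R); C6–OSiEt3; C15–OSi(t-Bu)Me2 | C1C(=O)O[C@@H]2C[C@@H](C)CCC/C(CO[Si](C)(C)C(C)(C)C)=C\[C@@H](O[Si](CC)(CC)CC)[C@@H]12 | intermediate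
40 | C11 (dimethylamino)methyl lactone (C11 epimers) | CN(C)CC1C(=O)O[C@@H]2C[C@@H](C)CCC/C(CO[Si](C)(C)C(C)(C)C)=C\[C@@H](O[Si](CC)(CC)CC)[C@@H]12 | intermediate (not isolated)
41 | C11 (trimethylammonio)methyl lactone iodide | C[N+](C)(C)CC1C(=O)O[C@@H]2C[C@@H](C)CCC/C(CO[Si](C)(C)C(C)(C)C)=C\[C@@H](O[Si](CC)(CC)CC)[C@@H]12.[I-] | intermediate (not isolated)
42 | α-methylene lactone; C6–OSiEt3; C15–OSi(t-Bu)Me2 | C=C1C(=O)O[C@@H]2C[C@@H](C)CCC/C(CO[Si](C)(C)C(C)(C)C)=C\[C@@H](O[Si](CC)(CC)CC)[C@@H]12 | intermediate
43 | α-methylene lactone with free C6–OH; C15–OSi(t-Bu)Me2 | C=C1C(=O)O[C@@H]2C[C@@H](C)CCC/C(CO[Si](C)(C)C(C)(C)C)=C\[C@@H](O)[C@@H]12 | intermediate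
44 | but-2-yne-1,4-diol | OCC#CCO | starting material
45 | (Z)-2-iodobut-2-ene-1,4-diol | OC/C=C(\I)CO | intermediate
46 | (Z)-1,4-bis(tert-butyldimethylsilyloxy)-2-iodobut-2-ene | CC(C)(C)[Si](C)(C)OC/C=C(\I)CO[Si](C)(C)C(C)(C)C | intermediate
47 | (Z)-1,4-bis(tert-butyldimethylsilyloxy)but-2-en-2-ylmagnesium chloride | CC(C)(C)[Si](C)(C)OC/C=C(\[Mg]Cl)CO[Si](C)(C)C(C)(C)C | intermediate (not isolated)
48 | (Z)-4-(tert-butyldimethylsilyloxy)-2-[(tert-butyldimethylsilyloxy)methyl]but-2-enoic acid | CC(C)(C)[Si](C)(C)OC/C=C(\C(=O)O)CO[Si](C)(C)C(C)(C)C | intermediate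
49 | mixed anhydride of 48 with 2,4,6-trichlorobenzoic acid | CC(C)(C)[Si](C)(C)OC/C=C(\C(=O)OC(=O)c1c(Cl)cc(Cl)cc1Cl)CO[Si](C)(C)C(C)(C)C | intermediate (not isolated)
50 | tris(tert-butyldimethylsilyl) ether of 51 (C15–O and both side-chain oxygens silylated) | C=C1C(=O)O[C@@H]2C[C@@H](C)CCC/C(CO[Si](C)(C)C(C)(C)C)=C\[C@@H](OC(=O)/C(=C\CO[Si](C)(C)C(C)(C)C)CO[Si](C)(C)C(C)(C)C)[C@@H]12 | intermediate
51 | CNP0131216.1: (6R,7S,8R,10S) trans-fused α-methylene 8,12-lactone of the ring-cis C4=C5 cyclodecene with C15–OH and C6 (Z)-4-hydroxy-2-(hydroxymethyl)but-2-enoate | C=C1C(=O)O[C@@H]2C[C@@H](C)CCC/C(CO)=C\[C@@H](OC(=O)/C(=C\CO)CO)[C@@H]12 | target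

## Step count and least certain steps

Total: 31 steps. Longest linear sequence: 24 steps (steps 4, 5, 7–26, 30 and 31, from ethane-1,2-diol 6).

Step 19 (key step, proposed new method). The alkoxide may be consumed by competing processes before or after fragmentation: transfer of the C6 silyl group to O8 across the cyclobutane, 5-endo opening of the oxirane at C15 to a cyclic ether, or enolisation of the product ketone followed by loss of the C6 silyloxy group. All of these start from the same anion, and the rate of the desired heterolysis depends on how well the ring can hold the C5–C8 and C4–O bonds anti.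

Step 13. Poor facial selectivity of the carbonyl addition is the main danger: the branched C5 substituent shields the face that the nucleophile must use, and the wrong C8 epimer cannot close the cis-fused ring in step 14; incomplete silylation of the hindered alkoxide is a second weakness. Fallback, from 19 and 5 back to 27: rhodium-catalysed hydroformylation of 5 (Rh(acac)(CO)2, Xantphos, CO/H2) would give (5S)-6-bromo-5-methylhexanal F1. Aldol addition of the lithium enolate of 19 to F1 with silylation in the flask would give bromo ketone F2. SmI2 (divalent samarium) with HMPA would then form C8–C9 by intramolecular Barbier reaction, in which the tether on C5 can only reach the face of C8 cis to C4, giving bicyclic alcohol F3. Silylation (Me3SiOTf, 2,6-lutidine) returns to 27 without metathesis or hydrogenation.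

Step 17. Facial selectivity of ylide addition may be low or reversed, because the C8 silyloxy group lies on the same face as the intended trajectory; enolisation of the hindered ketone by the basic ylide is a further drain. Fallback, from 29 back to 30: Wittig methylenation (Ph3P=CH2) would give exocyclic alkene F4, and epoxidation with m-CPBA (NaHCO3) would deliver oxygen from the more open face. Since carbon and oxygen then change roles, this sequence gives the C4 epimer opposite to that of direct ylide addition and leads to 30 if the ylide prefers the face syn to C6.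

Step 21 (with step 24). Hydride delivery may occur from the other face if the ten-membered ring reacts through a conformer with the carbonyl oxygen remote from the side chain; the SN2 lactonisation may also lose material to elimination. Fallback, from 34 back to 39: if reduction gives the alcohol trans to the side chain F5, the mesylate is dropped; DDQ would give diol F6, and oxidative lactonisation (TEMPO, PhI(OAc)2) would close the lactone with retention at C8 to 39.

Step 30. Isomerisation of the (Z)-enoate to the more stable E isomer by reversible conjugate addition of the acyl-transfer catalyst, and slow acylation of the hindered allylic alcohol, are the likely problems. Fallback, from 43 and 46 to 50: palladium-catalysed alkoxycarbonylation of alkenyl iodide 46 under CO (Pd(PPh3)4, zerovalent palladium, Et3N, DMF) with 43 as the nucleophile forms the same ester through an acylpalladium species with retention of geometry and without an activated acyl–pyridinium intermediate; no new compound is involved.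

## Further compounds

F1 | step 13 | (5S)-6-bromo-5-methylhexanal | O=CCCC[C@H](C)CBr
F2 | step 13 | cyclobutanone with C5–CH(OSiMe3)(CH2)3CH(CH3)CH2Br trans to C6–OSiEt3 (C4 epimers) | O=C1[C@H](C(O[Si](C)(C)C)CCC[C@H](C)CBr)[C@@H](O[Si](CC)(CC)CC)[C@H]1CCOCc1ccc2ccccc2c1
F3 | step 13 | cis-fused bicyclo[6.2.0]decan-1-ol with C4–OSiMe3; C6–OSiEt3; C12–ONAP | O[C@@]12C[C@@H](C)CCCC(O[Si](C)(C)C)[C@@H]1[C@@H](O[Si](CC)(CC)CC)[C@H]2CCOCc1ccc2ccccc2c1
F4 | step 17 | bicyclic C4 exocyclic methylene compound; C8–OSiMe3; C6–OSiEt3; C12–ONAP | C[Si](C)(C)O[C@@]12C[C@@H](C)CCCC(=C)[C@@H]1[C@@H](O[Si](CC)(CC)CC)[C@H]2CCOCc1ccc2ccccc2c1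
F5 | step 21 | C8 alcohol with O8 trans to the C7 side chain (8R); C15–OSi(t-Bu)Me2; C6–OSiEt3; C12–ONAP | O[C@@H]1C[C@@H](C)CCC/C(CO[Si](C)(C)C(C)(C)C)=C\[C@@H](O[Si](CC)(CC)CC)[C@H]1CCOCc1ccc2ccccc2c1
F6 | step 21 | C8,C12 diol (8R); C15–OSi(t-Bu)Me2; C6–OSiEt3 | O[C@@H]1C[C@@H](C)CCC/C(CO[Si](C)(C)C(C)(C)C)=C\[C@@H](O[Si](CC)(CC)CC)[C@H]1CCO
F0 | step 30 | none | none
A1 | alternative 1 | bicyclic methylene lactone with C6–OSiEt3 and C15–OSi(t-Bu)Me2 (identical with 42) | C=C1C(=O)O[C@@H]2C[C@@H](C)CCC/C(CO[Si](C)(C)C(C)(C)C)=C\[C@@H](O[Si](CC)(CC)CC)[C@@H]12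
A2 | alternative 1 | open-chain C8 aldehyde with methyl 2-(bromomethyl)enoate at C11 | O=CC[C@@H](C)CCC/C(CO[Si](C)(C)C(C)(C)C)=C\[C@@H](O[Si](CC)(CC)CC)/C=C(\CBr)C(=O)OC
A3 | alternative 2 | bicyclic lactone with free C6 hydroxyl, lacking C13 | C1C(=O)O[C@@H]2C[C@@H](C)CCC/C(CO[Si](C)(C)C(C)(C)C)=C\[C@@H](O)[C@@H]12
A4 | alternative 2 | γ-lactone with C6 aldehyde on C7 and (E)-alkenyl iodide at C5 (iodine cis to C3) | O=C[C@H]1CC(=O)O[C@@H]1C[C@@H](C)CCC/C(CO[Si](C)(C)C(C)(C)C)=C\I
A5 | alternative 3 | cyclodecenol with free C6 hydroxyl and the C11 methylene unit on C7 | C=C(CO[Si](CC)(CC)CC)[C@H]1[C@H](O[Si](CC)(CC)CC)C[C@@H](C)CCC/C(CO[Si](C)(C)C(C)(C)C)=C\[C@H]1O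
A6 | alternative 3 | thirteen-membered diallyl ether (oxygen between C6 and C13) | O1C/C(CO[Si](CC)(CC)CC)=C\[C@H](O[Si](CC)(CC)CC)C[C@@H](C)CCC/C(CO[Si](C)(C)C(C)(C)C)=C\C1
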